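**Retrosynthetic overview**
1. The 5α-hydroxy-4(15)-ene unit of ring A is the allylically transposed (Schenck ene) form of a C4(CH3)=C5 alkene. The C3 angelate, C8 acetate and C12 methyl ester are late acylations and oxidations on an 8β-oxygenated α-cyperone core.
2. Key disconnection: C1–C10 and C4–C5 are cut together. Ring A falls away as pent-1-en-3-one (C1–C2–C3(=O)–C4–C15, used as its 2-silyl derivative). Ring B remains as a 2-methylcyclohexenone whose enolate is generated by conjugate hydride addition.
3. Enabling feature: the fusion pair C5 (oxygen-bearing) / C10 (methyl-bearing, quaternary) shared by rings A and B is a latent 2-methylcyclohexanone (donor C10, acceptor C5). The arc C1–C2–C3(O)–C4(C15) of ring A is a latent vinyl ketone (acceptor C1, donor C4). The axial 8β-oxygen on ring B lies 1,3-syn to the β face of C10 and blocks it.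
4. Ring B with C7, C11–C13 and C14 is (R)-carvone. C8–O comes from [4+2] oxygenation of its linear dienol ether (anti to the isopropenyl group), followed by Mitsunobu inversion to the cis acetate.
5. Ring order: ring B (chiral pool) first, ring A second (key step). Stereocentres are set in the order C7 (pool), C8, C10, C3, C5.

Key step: step 5

Remark: eudesmane numbering is used throughout (ring A = C1–C5, C10; ring B = C5–C10; C14 on C10, C15 on C4, C11–C13 on C7). β is the face of the C10 methyl group.

**Step 1**
Reactants: 1 (R)-(−)-carvone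
Product: 2 linear silyl dienol ether, (S)-trimethyl{[2-methyl-5-(prop-1-en-2-yl)cyclohexa-1,3-dien-1-yl]oxy}silane
Conditions: TMSCl, NaI, Et3N, MeCN, rt
Reagents that add atoms: chlorotrimethylsilane, C[Si](C)(C)Cl
Why: Thermodynamic enol silylation with TMSI made in situ, in which reversible O-silylation and deprotonation (Et3NH+ I− as proton shuttle) should funnel to the linear 1-silyloxy-1,3-diene with the tetrasubstituted enol double bond, as in the 3,5-dienol ethers of 4-en-3-ones; C7 is not touched.

**Step 2**
Reactants: 2 linear silyl dienol ether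
Product: 5 trans-4-hydroxycarvone, (4S,5R)-4-hydroxy-2-methyl-5-(prop-1-en-2-yl)cyclohex-2-en-1-one, via silyloxy endoperoxide 3 (not isolated), via γ-hydroperoxy enone 4 (not isolated)
Conditions: O2, TPP (cat.), hν, CH2Cl2, −78 °C; then MeOH, PPh3, −78 °C → rt
Reagents that add atoms: dioxygen (as singlet oxygen), O=O
Why: [4+2] cycloaddition of singlet oxygen to the electron-rich s-cis diene (the isopropenyl group is inert) from the face anti to the neighbouring isopropenyl group sets C8 (O α), methanolysis collapses the silyl peroxyketal to the γ-hydroperoxy enone, and PPh3 reduces the O–O bond, which amounts to a regiochemically unambiguous vinylogous γ-oxygenation.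

**Step 3**
Reactants: 5 trans-4-hydroxycarvone
Product: 6 cis-4-acetoxycarvone, (1R,6R)-3-methyl-4-oxo-6-(prop-1-en-2-yl)cyclohex-2-en-1-yl acetate
Conditions: AcOH, PPh3, DIAD, toluene, −20 °C → rt
Reagents that add atoms: acetic acid, CC(=O)O
Why: Mitsunobu reaction, in which acetate displaces the oxyphosphonium group in an SN2 step and inverts C8 (S → R) so that oxygen becomes cis to the isopropenyl group; the pseudo-equatorial leaving group has no antiperiplanar C7–H, which disfavours elimination and aromatisation.

**Step 4**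
Reactants: 7 (1-bromovinyl)trimethylsilane; 8 N-methoxy-N-methylpropanamide
Product: 10 2-(trimethylsilyl)pent-1-en-3-one, via [1-(trimethylsilyl)vinyl]magnesium bromide 9 (not isolated)
Conditions: Mg, THF, reflux; then 8, 0 °C; aq NH4Cl
Reagents that add atoms: none
Why: Grignard formation followed by Weinreb ketone synthesis, in which the chelated tetrahedral adduct prevents over-addition; no stereocentre is formed.

**Step 5**
Reactants: 6 cis-4-acetoxycarvone; 10 2-(trimethylsilyl)pent-1-en-3-one
Product: 13 8β-hydroxyeudesma-4,11-dien-3-one (8β-hydroxy-α-cyperone; 7α-H, 10β-CH3), via lithium enolate 11 (not isolated), via lithium enolate of the Michael adduct 12 (not isolated)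
Conditions: L-Selectride (1.0 equiv), THF, −78 °C; 10, −78 → −20 °C; then NaOMe, MeOH, −20 → 50 °C (one flask, no work-up in between)
Reagents that add atoms: none
Why: L-Selectride adds hydride 1,4 to C9 of the β-unsubstituted enone and places the enolate regiospecifically between C5–O and C10 (11); C10 then adds in a Michael reaction to the CH2 terminus of 10 (bond C1–C10), the silicon-stabilised enolate 12 being too weakly basic to polymerise the acceptor or scramble the ring enolate, and methoxide finally removes silicon and the acetyl group, moves the side-chain enolate to C4 and drives the aldol condensation onto C5 (bond C4–C5, then loss of water). The closest known reaction type is the Robinson annulation of a reductively generated, regiodefined enolate with an α-silyl vinyl ketone. Ring A, the only ring closed, forms in a 6-(enolendo)-exo-trig aldol mode. C10 is the only new stereocentre and is controlled by ring B: in the half-chair with equatorial isopropenyl the stereoelectronically preferred axial (β) trajectory runs 1,3-syn-axial into the 8β-acetoxy group, so the acceptor should enter from the α face through the flipped half-chair, which leaves the methyl group β, cis to the C7 and C8 substituents. The step needs 1,4- over 1,2-reduction (secured by the unsubstituted C9 and the bulky hydride), alkylation at C10 rather than C6 (secured by the origin of the enolate in the enone) and survival of the acetate until the bond at C10 is made (secured by −78 °C and the late addition of methoxide). C7 and C8 are not enolisable and stay untouched.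

**Step 6**
Reactants: 13 8β-hydroxyeudesma-4,11-dien-3-one
Product: 14 8β-acetoxyeudesma-4,11-dien-3-one
Conditions: Ac2O, DMAP, Et3N, CH2Cl2, rt
Reagents that add atoms: acetic anhydride, CC(=O)OC(C)=O
Why: DMAP-catalysed O-acylation of the only hydroxyl group (axial, secondary); the C–O bond is not broken, so C8 keeps its configuration, and the acetate is in place before C12 becomes an ester, which rules out lactonisation.

**Step 7**
Reactants: 14 8β-acetoxyeudesma-4,11-dien-3-one
Product: 16 8β-acetoxy-3-oxoeudesma-4,11(13)-dien-12-al, via 8β-acetoxy-12-hydroxyeudesma-4,11(13)-dien-3-one 15 (not isolated)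
Conditions: SeO2 (cat.), t-BuOOH, CH2Cl2, rt; then MnO2, CH2Cl2, rt
Reagents that add atoms: selenium dioxide, O=[Se]=O; tert-butyl hydroperoxide, CC(C)(C)OO
Why: Riley allylic oxidation (ene, then [2,3] shift) at the methyl group of the only electron-rich alkene, since the enone C=C is deactivated and C7–H is shielded and inductively deactivated by the neighbouring acetate; MnO2 then takes the allylic alcohol to the enal.

**Step 8**
Reactants: 16 8β-acetoxy-3-oxoeudesma-4,11(13)-dien-12-al
Product: 17 8β-acetoxy-3-oxoeudesma-4,11(13)-dien-12-oic acid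
Conditions: NaClO2, NaH2PO4, 2-methylbut-2-ene, t-BuOH/H2O, rt
Reagents that add atoms: sodium chlorite, [Na+].[O-]Cl=O
Why: Pinnick oxidation, which is selective for the aldehyde and leaves the alkenes, the enone and the acetate alone because the scavenger removes HOCl.

**Step 9**
Reactants: 17 8β-acetoxy-3-oxoeudesma-4,11(13)-dien-12-oic acid
Product: 18 methyl 8β-acetoxy-3-oxoeudesma-4,11(13)-dien-12-oate
Conditions: MeI, K2CO3, DMF, rt
Reagents that add atoms: iodomethane, CI
Why: SN2 O-alkylation of the carboxylate, which avoids dipolar cycloaddition of a diazoalkane to the acrylate and does not touch the acetate.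

**Step 10**
Reactants: 18 methyl 8β-acetoxy-3-oxoeudesma-4,11(13)-dien-12-oate
Product: 19 methyl 8β-acetoxy-3β-hydroxyeudesma-4,11(13)-dien-12-oate
Conditions: NaBH4, CeCl3·7H2O, MeOH, −78 → 0 °C
Reagents that add atoms: none
Why: Luche 1,2-reduction, in which hydride is delivered axially from the α face, opposite the 10β-methyl group, to give the equatorial 3β-alcohol as with 4-en-3-ones of the steroid type; the α-substituted acrylate and the acetate are not reduced.

**Step 11**
Reactants: 19 methyl 8β-acetoxy-3β-hydroxyeudesma-4,11(13)-dien-12-oate; 20 angelic acid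
Product: 22 methyl 8β-acetoxy-3β-angeloyloxyeudesma-4,11(13)-dien-12-oate, via angelic 2,4,6-trichlorobenzoic anhydride 21 (not isolated)
Conditions: 20, 2,4,6-Cl3C6H2COCl, Et3N, toluene, rt; then 19, 80 °C
Reagents that add atoms: none
Why: Yamaguchi-type mixed-anhydride esterification without a nucleophilic catalyst, the protocol that transfers the angeloyl group without Z → E isomerisation; O-acylation retains the configuration at C3.

**Step 12**
Reactants: 22 methyl 8β-acetoxy-3β-angeloyloxyeudesma-4,11(13)-dien-12-oate
Product: 24 target, methyl 8β-acetoxy-3β-angeloyloxy-5α-hydroxyeudesma-4(15),11(13)-dien-12-oate, via 5α-hydroperoxide 23 (not isolated)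
Conditions: O2, TPP (cat.), hν, CH2Cl2, 0 °C; then PPh3
Reagents that add atoms: dioxygen (as singlet oxygen), O=O
Why: Schenck ene reaction, in which singlet oxygen attacks the only electron-rich alkene (C4=C5) from the α face, opposite the 10β-methyl and 3β-angelate groups, and takes a hydrogen from the C15 methyl group (geminal to the acyloxy-bearing C3 and more reactive than ring CH2), so oxygen ends on C5 (5α) and the alkene moves to C4=C15; PPh3 reduces the hydroperoxide.

**Compound list**
1 | (R)-(−)-carvone, (5R)-2-methyl-5-(prop-1-en-2-yl)cyclohex-2-en-1-one | C=C(C)[C@H]1CC(=O)C(C)=CC1 | starting material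
2 | (S)-trimethyl{[2-methyl-5-(prop-1-en-2-yl)cyclohexa-1,3-dien-1-yl]oxy}silane | C=C(C)[C@H]1CC(O[Si](C)(C)C)=C(C)C=C1 | intermediate
3 | 6-methyl-8-(prop-1-en-2-yl)-1-(trimethylsilyloxy)-2,3-dioxabicyclo[2.2.2]oct-5-ene, O–O bridge anti to isopropenyl | C=C(C)[C@H]1C[C@]2(O[Si](C)(C)C)OO[C@H]1C=C2C | intermediate
4 | (4S,5R)-4-hydroperoxy-2-methyl-5-(prop-1-en-2-yl)cyclohex-2-en-1-one | C=C(C)[C@H]1CC(=O)C(C)=C[C@@H]1OO | intermediate
5 | trans-4-hydroxycarvone, (4S,5R)-4-hydroxy-2-methyl-5-(prop-1-en-2-yl)cyclohex-2-en-1-one | C=C(C)[C@H]1CC(=O)C(C)=C[C@@H]1O | intermediate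
6 | cis-4-acetoxycarvone, (1R,6R)-3-methyl-4-oxo-6-(prop-1-en-2-yl)cyclohex-2-en-1-yl acetate | C=C(C)[C@H]1CC(=O)C(C)=C[C@H]1OC(C)=O | intermediate
7 | (1-bromovinyl)trimethylsilane | C=C(Br)[Si](C)(C)C | starting material
8 | N-methoxy-N-methylpropanamide | CCC(=O)N(C)OC | starting material
9 | [1-(trimethylsilyl)vinyl]magnesium bromide | C=C([Mg]Br)[Si](C)(C)C | intermediate
10 | 2-(trimethylsilyl)pent-1-en-3-one | C=C([Si](C)(C)C)C(=O)CC | intermediate
11 | lithium enolate (C5–O/C10) of cis-4-acetoxydihydrocarvone | C=C(C)[C@H]1CC([O-])=C(C)C[C@H]1OC(C)=O.[Li+] | intermediate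
12 | lithium enolate of the Michael adduct (10β-CH3, 10α-CH2 side chain, α-silyl enolate) | C=C(C)[C@H]1CC(=O)[C@](C)(CC(=C([O-])CC)[Si](C)(C)C)C[C@H]1OC(C)=O.[Li+] | intermediate
13 | 8β-hydroxyeudesma-4,11-dien-3-one | C=C(C)[C@H]1CC2=C(C)C(=O)CC[C@]2(C)C[C@H]1O | intermediate
14 | 8β-acetoxyeudesma-4,11-dien-3-one | C=C(C)[C@H]1CC2=C(C)C(=O)CC[C@]2(C)C[C@H]1OC(C)=O | intermediate
15 | 8β-acetoxy-12-hydroxyeudesma-4,11(13)-dien-3-one | C=C(CO)[C@H]1CC2=C(C)C(=O)CC[C@]2(C)C[C@H]1OC(C)=O | intermediate
16 | 8β-acetoxy-3-oxoeudesma-4,11(13)-dien-12-al | C=C(C=O)[C@H]1CC2=C(C)C(=O)CC[C@]2(C)C[C@H]1OC(C)=O | intermediate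
17 | 8β-acetoxy-3-oxoeudesma-4,11(13)-dien-12-oic acid | C=C(C(=O)O)[C@H]1CC2=C(C)C(=O)CC[C@]2(C)C[C@H]1OC(C)=O | intermediate
18 | methyl 8β-acetoxy-3-oxoeudesma-4,11(13)-dien-12-oate | C=C(C(=O)OC)[C@H]1CC2=C(C)C(=O)CC[C@]2(C)C[C@H]1OC(C)=O | intermediate
19 | methyl 8β-acetoxy-3β-hydroxyeudesma-4,11(13)-dien-12-oate | C=C(C(=O)OC)[C@H]1CC2=C(C)[C@@H](O)CC[C@]2(C)C[C@H]1OC(C)=O | intermediate
20 | angelic acid, (Z)-2-methylbut-2-enoic acid | C/C=C(/C)C(=O)O | starting material
21 | angelic 2,4,6-trichlorobenzoic anhydride | C/C=C(/C)C(=O)OC(=O)c1c(Cl)cc(Cl)cc1Cl | intermediate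
22 | methyl 8β-acetoxy-3β-angeloyloxyeudesma-4,11(13)-dien-12-oate | C=C(C(=O)OC)[C@H]1CC2=C(C)[C@@H](OC(=O)/C(C)=C\C)CC[C@]2(C)C[C@H]1OC(C)=O | intermediate
23 | methyl 8β-acetoxy-3β-angeloyloxy-5α-hydroperoxyeudesma-4(15),11(13)-dien-12-oate | C=C(C(=O)OC)[C@H]1C[C@@]2(OO)C(=C)[C@@H](OC(=O)/C(C)=C\C)CC[C@]2(C)C[C@H]1OC(C)=O | intermediate
24 | methyl 8β-acetoxy-3β-angeloyloxy-5α-hydroxyeudesma-4(15),11(13)-dien-12-oate (CNP0179024.1) | C=C(C(=O)OC)[C@H]1C[C@@]2(O)C(=C)[C@@H](OC(=O)/C(C)=C\C)CC[C@]2(C)C[C@H]1OC(C)=O | target

**Step count**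
Total step count: 12. Longest linear sequence: 11 (steps 1–3 and 5–12).

**Steps most likely to fail**

Step 1. The silylation may proceed by deprotonation at C6 instead of C8, giving the cross-conjugated dienol ether, or ring B may drift towards aromatisation.
- The fallback is an allylic C–H oxidation and hydride route. It sets out from 1, returns at 6, and also by-passes the oxygenation of step 2 and the inversion of step 3.
- Luche reduction of 1 gives (−)-cis-carveol F1, which is silylated (TBSCl, imidazole) to cis-carveol TBS ether F2.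
- CrO3·3,5-dimethylpyrazole oxidises the only free allylic ring CH2 (C8) to the transposed enone, cis-4-(tert-butyldimethylsilyloxy)-3-methyl-6-(prop-1-en-2-yl)cyclohex-2-en-1-one F3.
- A second Luche reduction delivers hydride anti to the isopropenyl and silyloxy groups and gives the all-cis 8β-alcohol F4.
- Acetylation gives the all-cis silyloxy acetate F5. HF·pyridine then frees the C5 allylic alcohol in hydroxy acetate F6, and MnO2 oxidises it to 6.

Step 5. The Michael addition at the tetrasubstituted enolate carbon may be outrun by proton transfer or by oligomerisation of the acceptor, or the facial selectivity at C10 may be poor.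
- The fallback is a neutral, auxiliary-controlled aza-ene type Michael addition of a chiral imine. It sets out from 6 and returns at 13.
- 6 is reduced 1,4 with L-Selectride and protonated to cis-4-acetoxydihydrocarvone F7.
- F7 is condensed with (R)-1-phenylethylamine to the imine F8.
- The more substituted secondary enamine tautomer of F8 adds to pent-1-en-3-one, with the auxiliary reinforcing the ring-B bias, to give the keto imine F9.
- Aqueous acetic acid hydrolyses F9 to the 1,5-diketone F10. NaOMe/MeOH then closes ring A by aldol condensation, with loss of the acetate, to give 13.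

Step 12. Hydrogen abstraction may take place at C6 instead of C15, putting oxygen on C4, or face selectivity may erode.
- The fallback is epoxidation followed by a syn β-elimination. It sets out from 22 and returns at 24.
- m-CPBA epoxidises the only electron-rich alkene from the α face to the 4α,5α-epoxide F11.
- Diethylaluminium 2,2,6,6-tetramethylpiperidide (benzene, 0 °C) then removes a proton of the unhindered C15 methyl group syn to the coordinated oxygen. This opens the C4–O bond and gives 24.

**Further compounds**
F1 | step 1 | (−)-cis-carveol, (1R,5R)-2-methyl-5-(prop-1-en-2-yl)cyclohex-2-en-1-ol | C=C(C)[C@H]1C[C@@H](O)C(C)=CC1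
F2 | step 1 | cis-carveol TBS ether | C=C(C)[C@H]1C[C@@H](O[Si](C)(C)C(C)(C)C)C(C)=CC1
F3 | step 1 | cis-4-(tert-butyldimethylsilyloxy)-3-methyl-6-(prop-1-en-2-yl)cyclohex-2-en-1-one | C=C(C)[C@H]1C[C@@H](O[Si](C)(C)C(C)(C)C)C(C)=CC1=O
F4 | step 1 | all-cis 4-(tert-butyldimethylsilyloxy)-3-methyl-6-(prop-1-en-2-yl)cyclohex-2-en-1-ol (8β-alcohol) | C=C(C)[C@H]1C[C@@H](O[Si](C)(C)C(C)(C)C)C(C)=C[C@H]1O
F5 | step 1 | all-cis 4-(tert-butyldimethylsilyloxy)-3-methyl-6-(prop-1-en-2-yl)cyclohex-2-en-1-yl acetate | C=C(C)[C@H]1C[C@@H](O[Si](C)(C)C(C)(C)C)C(C)=C[C@H]1OC(C)=O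
F6 | step 1 | all-cis 4-hydroxy-3-methyl-6-(prop-1-en-2-yl)cyclohex-2-en-1-yl acetate | C=C(C)[C@H]1C[C@@H](O)C(C)=C[C@H]1OC(C)=O
F7 | step 5 | cis-4-acetoxydihydrocarvone (epimers at the methyl-bearing carbon) | C=C(C)[C@H]1CC(=O)C(C)C[C@H]1OC(C)=O
F8 | step 5 | (R)-1-phenylethyl imine of F7 | C=C(C)[C@H]1CC(=N[C@H](C)c2ccccc2)C(C)C[C@H]1OC(C)=O
F9 | step 5 | keto imine, Michael adduct of F8 with pent-1-en-3-one (10β-CH3) | C=C(C)[C@H]1CC(=N[C@H](C)c2ccccc2)[C@](C)(CCC(=O)CC)C[C@H]1OC(C)=O
F10 | step 5 | 1,5-diketone, 2-methyl-2-(3-oxopentyl) derivative of cis-4-acetoxydihydrocarvone (10β-CH3) | C=C(C)[C@H]1CC(=O)[C@](C)(CCC(=O)CC)C[C@H]1OC(C)=O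
F11 | step 12 | methyl 8β-acetoxy-3β-angeloyloxy-4α,5α-epoxyeudesm-11(13)-en-12-oate | C=C(C(=O)OC)[C@H]1C[C@@]2(O3)[C@@]3(C)[C@@H](OC(=O)/C(C)=C\C)CC[C@]2(C)C[C@H]1OC(C)=O
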